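## The problem

The target is an aromatic bisabolane-type ester with a single stereocenter. Its benzene ring (aryl C1–C6) is pentasubstituted: C1 carries the side chain, C2 a free hydroxyl, C3 a methoxy, C4 a methyl, C5 a methoxy, and C6 is the only CH. The side chain is a 1,1-disubstituted alkene joined through its internal carbon to aryl C1 and to the (S)-carbinol carbon, which bears the angelate ester and a prenyl group. The chain is easy to build; the difficulty lies in the ring, where the two para oxygens must end up different (OH at C2, OMe at C5) and the third oxygen must sit at C3, not C6. The stereocenter is isolated, so it must be set by a reagent or catalyst; once acylated, its C–O bond is allylic and must not meet acids, Lewis acids or zerovalent palladium. The angelate is the Z isomer and goes over to the tiglate with nucleophilic acylation catalysts or strong base. The free phenol is acylated more easily than the secondary alcohol and, as a 4-methoxyphenol, is readily oxidised to a quinone, so any route with phenol and alcohol free together needs a protecting group whose removal spares all of the above. The feature that makes the key step possible: ring atoms C2 (OH) and C5 (OMe) are para, the bulky chain at C1 is next to the hydroxyl and C6 carries hydrogen, which is the fingerprint of a chromium carbene benzannulation (C2 from a carbonyl ligand, C5 from the carbene carbon, C1 and C6 from a terminal alkyne, C3 and C4 from the alkene of an alkenylcarbene ligand).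

## Retrosynthesis

**16 ⇒ 9 + 14.** Three ring bonds are cut at once (C5–C6, C1–C2, C2–C3), with C2 and its oxygen traced back to a carbonyl ligand.
- This leaves the terminal enyne ester 9 (its CH becomes C6, its internal alkyne carbon C1) and the alkenylcarbene complex 14 (carbene carbon becomes C5 with its OMe, α-carbon becomes C4 with its methyl, β-carbon becomes C3 with its OMe).
- In favour of this cut: the annulation gives a 4-methoxyphenol whose free OH comes from CO and whose OMe comes from the carbene, which is exactly the differentiation the target needs, and it places the alkyne substituent next to the hydroxyl.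
- Against the neighbouring cuts: a vinylketene–alkyne (Danheiser) annulation would put the chain meta to the hydroxyl for a terminal alkyne, and a squarate ring expansion delivers the two para oxygens the wrong way round.
- Because the conditions are neutral, the angelate can be in place before the ring exists. The phenol is then never present together with an acylating agent and no protecting group is needed.
- The precursors are two open-chain pieces with one stereocenter between them.
- The forward reaction must give one regioisomer, insert CO despite the donor substituent, and choose the alkyne over two alkenes and an enoate.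

**9 ⇒ 6 + 7.** The acyl–oxygen bond of the ester is cut. The acylation is placed here, before the arene is made, for the reason above. It must keep the Z geometry, which a mixed anhydride 8 without nucleophilic catalyst should do, and it leaves the carbinol C–O bond untouched.

**6 ⇒ 5 ⇒ 2 + 4.** The silyl cap on the alkyne is removed (5), then the bond between the carbinol carbon and the internal alkene carbon is cut.
- Both fragments are achiral: aldehyde 2 (six carbons) and alkenyl triflate 4 (four carbons plus silicon). The stereocenter is set in the C–C bond-forming step by a chiral chromium catalyst.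
- Cutting the carbinol–CH2 bond instead would demand a linear-selective prenylation of an unstable 2-alkynylacrolein. Reducing a cross-conjugated ketone would ask a catalyst to tell two similar groups apart.
- The forward reaction must be non-basic, because 2 is enolisable and its double bond moves into conjugation easily.

**2 ⇐ 1 and 4 ⇐ 3.** Aldehyde 2 is one oxidation from commercial alcohol 1. Triflate 4 is one enol sulfonylation from commercial ynone 3, which can enolise only towards its methyl group.

**14 ⇒ 11 ⇐ 10.** The Cr=C bond and the O–methyl bond of the carbene are cut (Fischer route). Alkenyllithium 12 adds to a carbonyl ligand of the metal hexacarbonyl, and the acylchromate 13 is O-methylated. Bromide 11 comes from commercial bromoacetal 10 by loss of methanol. The lithium and methoxy groups in 12 must be cis, or lithium methoxide is eliminated.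

## Roads not taken

**Alternative 1: aryl–alkenyl cross-coupling on a ready-made ring (the obvious route).**
- Cut: the bond between aryl C1 and the alkene carbon.
- Forward key step: Suzuki–Miyaura coupling (zerovalent palladium catalyst, aqueous base) of arylboronate A1 with enantioenriched 2-bromoallylic alcohol A2 to give diol A3, then acylation.
- Why the chosen plan is better:
  - A1 must be built by stepwise substitution of a simple dimethoxytoluene derivative. The position next to the phenol oxygen competes with the one activated by both methoxy groups, so a protected phenol and a directed metalation are needed (four to five steps).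
  - In A3 the phenol is acylated before the hindered allylic alcohol, so a protecting group must be carried through and removed last beside the angelate, the allylic ester and the styrene.
  - The stereocenter still needs its own asymmetric step (A2).
  - The chosen plan makes the ring and frees the phenol in one neutral step after the ester is in place.

**Alternative 2: squarate-based cyclobutenone ring expansion (Moore type).**
- Cut: C1–C2 by 6π closure, with C2–C3–C4–C5 taken as a cyclobutenone.
- Forward key step: an alkenyllithium adds to cyclobutenedione A4 at the carbonyl next to the methoxy-bearing carbon to give 4-alkenyl-4-hydroxycyclobutenone A5. Thermolysis (toluene, 110 °C; 4π opening to a dienylketene, 6π closure) gives hydroquinone A6.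
- Why the chosen plan is better:
  - The carbon pattern of A6 is right but both para oxygens are free hydroxyls. Even if the less hindered C5 hydroxyl could be methylated selectively, the hydroquinone is air-sensitive.
  - The alkenyllithium (a 2-lithiated 1,3-diene) cannot carry an ester, so the carbinol must be silyl-protected.
  - After desilylation the secondary alcohol would again have to be acylated beside the free C2 phenol.
  - The carbene annulation gives the same ring with the para oxygens already differentiated and the ester already present.

**Alternative 3: late aromatisation of a cyclohexane-1,3-dione.**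
- Cut: the C3(OMe)–C4(Me)–C5(OMe) unit is read as a 2-methyl-1,3-dione.
- Forward key step: dione A7, carrying the side chain at its C5, is aromatised by oxidative methanolysis (I2, MeOH) to the resorcinol dimethyl ether A8. The C2 hydroxyl is then introduced by ortho-lithiation, borylation and oxidation.
- Why the chosen plan is better:
  - A7 needs the chiral dienyl chain to be built on a Michael acceptor first.
  - The aromatising oxidant also attacks the prenyl and 1,1-disubstituted alkenes.
  - The C2 oxygen must still be forced in between two ortho substituents.
  - The phenol-before-ester problem returns, at a cost of several extra redox and protecting-group steps.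

Key step: step 8

Assumption: the facial preference of the chiral chromium catalyst in step 3 is not predicted here; the ligand antipode that gives the (S)-carbinol 5 is taken, to be confirmed by Mosher ester analysis before going on.

## Route

Step 1
Reactants: 1 4-methylpent-3-en-1-ol
Product: 2 4-methylpent-3-enal
Conditions: Dess–Martin periodinane, NaHCO3, CH2Cl2, 0 °C to rt; used as a cold solution
Reagents that add atoms: none
Why: Dess–Martin oxidation under buffered, amine-free conditions should avoid the base-induced shift of the β,γ double bond into conjugation; the volatile aldehyde is not concentrated to dryness.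

Step 2
Reactants: 3 4-(trimethylsilyl)but-3-yn-2-one
Product: 4 4-(trimethylsilyl)but-1-en-3-yn-2-yl trifluoromethanesulfonate
Conditions: Tf2O, 2,6-di-tert-butyl-4-methylpyridine, CH2Cl2, 0 °C to rt
Reagents that add atoms: trifluoromethanesulfonic anhydride, O=S(=O)(OS(=O)(=O)C(F)(F)F)C(F)(F)F
Why: Ketone-to-vinyl triflate conversion by O-sulfonylation and loss of a methyl proton; only the methyl side can enolise, so one regioisomer should form, and no enolate of the Michael-accepting ynone is generated.

Step 3
Reactants: 2 4-methylpent-3-enal, 4 4-(trimethylsilyl)but-1-en-3-yn-2-yl trifluoromethanesulfonate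
Product: 5 (4S)-7-methyl-3-methylidene-1-(trimethylsilyl)oct-6-en-1-yn-4-ol
Conditions: CrCl2 (10 mol %), chiral ligand N-[2-(4-isopropyl-4,5-dihydro-1,3-oxazol-2-yl)-6-methoxyphenyl]methanesulfonamide (11 mol %, antipode as assumed), proton sponge, NiCl2(2,9-dimethyl-1,10-phenanthroline) (2 mol %), Mn, ZrCp2Cl2, LiCl, MeCN, rt; aqueous work-up
Reagents that add atoms: none
Why: Catalytic asymmetric Nozaki–Hiyama–Kishi coupling: zerovalent nickel inserts into the C–OTf bond, the alkenyl group passes to chromium and adds to the aldehyde inside the chiral sulfonamide–oxazoline ligand sphere, which alone sets C4 (S) by face selection; the medium is non-basic, so 2 should neither enolise nor isomerise, and the silyl cap keeps the alkyne out of the nickel chemistry and hinders attack through the distal alkyne carbon.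

Step 4
Reactants: 5 (4S)-7-methyl-3-methylidene-1-(trimethylsilyl)oct-6-en-1-yn-4-ol
Product: 6 (4S)-7-methyl-3-methylideneoct-6-en-1-yn-4-ol
Conditions: K2CO3 (cat.), MeOH, 0 °C to rt
Reagents that add atoms: none
Why: Methanolysis of the alkynyl C–Si bond; the carbinol centre is not involved and should keep its configuration.

Step 5
Reactants: 6 (4S)-7-methyl-3-methylideneoct-6-en-1-yn-4-ol, 7 (2Z)-2-methylbut-2-enoic acid (angelic acid)
Product: 9 (4S)-7-methyl-3-methylideneoct-6-en-1-yn-4-yl (2Z)-2-methylbut-2-enoate, via mixed anhydride 8 (not isolated)
Conditions: 7, 2,4,6-trichlorobenzoyl chloride, Et3N, toluene, rt; then 6, 80 °C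
Reagents that add atoms: none
Why: Mixed-anhydride (Yamaguchi-type) esterification run without DMAP: the alcohol attacks the unhindered angeloyl carbonyl of 8, and with no nucleophilic catalyst or strong base present the reversible conjugate addition that turns angelate into tiglate should not occur; the carbinol C–O bond is not broken, so C4 is retained.

Step 6
Reactants: 10 2-bromo-1,1-dimethoxypropane
Product: 11 (Z)-2-bromo-1-methoxyprop-1-ene
Conditions: Me3SiOTf, i-Pr2NEt, CH2Cl2, −20 °C to rt; fractional distillation
Reagents that add atoms: none
Why: Silyl triflate-mediated acetal-to-enol ether elimination: ionisation to the oxocarbenium ion and deprotonation at the bromine-bearing carbon by the hindered amine; if both geometric isomers form, the isomer with Br cis to OMe is the one carried on.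

Step 7
Reactants: 11 (Z)-2-bromo-1-methoxyprop-1-ene
Product: 14 pentacarbonyl[(2Z)-1,3-dimethoxy-2-methylprop-2-en-1-ylidene]chromium, via alkenyllithium 12 (not isolated), via lithium acylchromate 13 (not isolated)
Conditions: t-BuLi (2 equiv), Et2O, −78 °C; Cr(CO)6, THF, −78 to 0 °C; Me3OBF4, CH2Cl2, 0 °C
Reagents that add atoms: chromium hexacarbonyl, O=C=[Cr](=C=O)(=C=O)(=C=O)(=C=O)=C=O; trimethyloxonium tetrafluoroborate, C[O+](C)C.F[B-](F)(F)F
Why: Fischer carbene synthesis: bromine–lithium exchange with retention gives 12, whose lithium is cis to the methoxy oxygen (internally coordinated and unable to undergo anti elimination); 12 adds to a carbonyl ligand and the acylchromate 13 is O-methylated by the Meerwein salt.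

Step 8
Reactants: 9 (4S)-7-methyl-3-methylideneoct-6-en-1-yn-4-yl (2Z)-2-methylbut-2-enoate, 14 pentacarbonyl[(2Z)-1,3-dimethoxy-2-methylprop-2-en-1-ylidene]chromium
Product: 16 (3S)-2-(2-hydroxy-3,5-dimethoxy-4-methylphenyl)-6-methylhepta-1,5-dien-3-yl (2Z)-2-methylbut-2-enoate, via arene tricarbonylchromium complex 15 (not isolated)
Conditions: 14 (1.3 equiv), THF (0.3 M), 50 °C, argon; then air, EtOAc, rt
Reagents that add atoms: none
Why: Dötz benzannulation of an alkenyl(methoxy)carbene chromium complex with a terminal conjugated enyne is the closest known reaction type. Thermal loss of one CO from 14 opens a site for the alkyne of 9, which inserts into the Cr=C bond with its substituted carbon remote from the methoxy-bearing carbene carbon, and CO insertion then gives a chromium-bound dienylketene. The ring (aryl C1–C6) is closed by a 6π electrocyclisation between the ketene carbon (C2) and the methoxy-bearing alkene carbon (C3), and tautomerisation gives the phenol as its Cr(CO)3 complex 15, from which air releases 16. No stereocenter is formed; the carbinol centre of 9 lies outside the reacting atoms and the medium is neutral, so it and the Z ester should be kept. Regioselectivity (chain at C1 next to OH, hydrogen at C6) follows from the steric rule for terminal alkynes, under which the alkyne substituent ends up beside the carbonyl-derived carbon. Chemoselectivity for the alkyne over the enoate and the two alkenes rests on the much faster alkyne insertion, since cyclopropanation by such complexes needs higher temperature and electron-poor or strained alkenes. The β-methoxy group makes 14 a push–pull system, so its E and Z forms interconvert and its geometry is not critical, but CO loss is slower and CO insertion less favoured than for simple alkenyl complexes, which is why a high concentration in THF is chosen. The nearest analogy for this donor pattern is the benzannulation of heteroaryl complexes such as 3-furyl ones, whose ring-closing carbon also bears oxygen.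

## Compound list

1 | 4-methylpent-3-en-1-ol | CC(C)=CCCO | starting material
2 | 4-methylpent-3-enal | CC(C)=CCC=O | intermediate
3 | 4-(trimethylsilyl)but-3-yn-2-one | CC(=O)C#C[Si](C)(C)C | starting material
4 | 4-(trimethylsilyl)but-1-en-3-yn-2-yl trifluoromethanesulfonate | C=C(OS(=O)(=O)C(F)(F)F)C#C[Si](C)(C)C | intermediate
5 | (4S)-7-methyl-3-methylidene-1-(trimethylsilyl)oct-6-en-1-yn-4-ol | C=C(C#C[Si](C)(C)C)[C@H](CC=C(C)C)O | intermediate
6 | (4S)-7-methyl-3-methylideneoct-6-en-1-yn-4-ol | C=C(C#C)[C@H](CC=C(C)C)O | intermediate
7 | (2Z)-2-methylbut-2-enoic acid (angelic acid) | C/C=C(/C)C(=O)O | starting material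
8 | (2Z)-2-methylbut-2-enoic 2,4,6-trichlorobenzoic anhydride | C/C=C(/C)C(=O)OC(=O)c1c(Cl)cc(Cl)cc1Cl | intermediate
9 | (4S)-7-methyl-3-methylideneoct-6-en-1-yn-4-yl (2Z)-2-methylbut-2-enoate | C=C(C#C)[C@H](CC=C(C)C)OC(=O)/C(C)=C\C | intermediate
10 | 2-bromo-1,1-dimethoxypropane (racemic) | COC(OC)C(C)Br | starting material
11 | (Z)-2-bromo-1-methoxyprop-1-ene | CO/C=C(/C)Br | intermediate
12 | [(E)-1-methoxyprop-1-en-2-yl]lithium | CO/C=C(/C)[Li] | intermediate
13 | lithium pentacarbonyl[(2Z)-3-methoxy-2-methylprop-2-enoyl]chromate | CO/C=C(/C)C([O-])=[Cr](=C=O)(=C=O)(=C=O)(=C=O)=C=O.[Li+] | intermediate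
14 | pentacarbonyl[(2Z)-1,3-dimethoxy-2-methylprop-2-en-1-ylidene]chromium | CO/C=C(/C)C(OC)=[Cr](=C=O)(=C=O)(=C=O)(=C=O)=C=O | intermediate
15 | tricarbonylchromium η6-arene complex of 16 (metal fragment written dot-joined) | C=C(c1cc(OC)c(C)c(OC)c1O)[C@H](CC=C(C)C)OC(=O)/C(C)=C\C.O=C=[Cr](=C=O)=C=O | intermediate
16 | (3S)-2-(2-hydroxy-3,5-dimethoxy-4-methylphenyl)-6-methylhepta-1,5-dien-3-yl (2Z)-2-methylbut-2-enoate | C=C(c1cc(OC)c(C)c(OC)c1O)[C@H](CC=C(C)C)OC(=O)/C(C)=C\C | target

## Step count and uncertain steps

Total: 8 steps. Longest linear sequence: 5 steps (steps 1, 3, 4, 5, 8).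

**Step 8 (key step).**
- What may go wrong:
  - The β-methoxy donor raises the electron density at chromium. The intermediate vinylcarbene may then close to a five-membered ring without CO insertion, or CO loss may be too slow at a temperature the enyne tolerates.
  - The prenyl alkene stands in a 1,6-relationship to the alkyne, so intramolecular cyclopropanation by the vinylcarbene could compete.
  - The product, a 4-methoxyphenol, may be over-oxidised during removal of the metal.
- Fallback: a preformed, protected ring replaces the annulation. It sets out from aldehyde 2 (with acid 7) and comes back to the route at 16.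
  - Commercial 2,4-dimethoxy-3-methylbenzaldehyde is oxidised (Dakin type: mCPBA; then NaOH, MeOH) to 2,4-dimethoxy-3-methylphenol F1.
  - F1 is protected (MOMCl, i-Pr2NEt) as 1-(methoxymethoxy)-2,4-dimethoxy-3-methylbenzene F2.
  - Lithiation next to the acetal oxygen (s-BuLi, TMEDA, THF, −78 °C) and acylation with N-methoxy-N-methylacetamide should give 1-[2-(methoxymethoxy)-3,5-dimethoxy-4-methylphenyl]ethan-1-one F3.
  - KN(SiMe3)2 and PhNTf2 convert F3 into 1-[2-(methoxymethoxy)-3,5-dimethoxy-4-methylphenyl]ethenyl trifluoromethanesulfonate F4.
  - F4 is coupled with 2 under the conditions of step 3 to (3S)-2-[2-(methoxymethoxy)-3,5-dimethoxy-4-methylphenyl]-6-methylhepta-1,5-dien-3-ol F5.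
  - F5 is esterified as in step 5 to (3S)-2-[2-(methoxymethoxy)-3,5-dimethoxy-4-methylphenyl]-6-methylhepta-1,5-dien-3-yl (2Z)-2-methylbut-2-enoate F6.
  - ZnBr2 and n-PrSH in CH2Cl2 at 0 °C then remove the acetal to give 16.

**Step 7.**
- What may go wrong:
  - Lithium methoxide may be eliminated from the alkenyllithium (giving propyne) while it waits for the sparingly soluble hexacarbonyl.
  - The wrong geometric isomer of 11 may be carried over; it eliminates at once.
- Fallback: the polarity of the Cr–C bond formation is reversed. It sets out from 11 and comes back at 14.
  - 12 is generated as before but quenched at −78 °C with CO2, a capture that needs no warming, to give (2Z)-3-methoxy-2-methylprop-2-enoic acid F7. This acid is also obtainable without any organolithium intermediate.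
  - Oxalyl chloride (cat. DMF) gives (2Z)-3-methoxy-2-methylprop-2-enoyl chloride F8.
  - F8 acylates Na2Cr(CO)5 (from Cr(CO)6 and NaC10H8, THF, −78 °C) to sodium pentacarbonyl[(2Z)-3-methoxy-2-methylprop-2-enoyl]chromate F9.
  - F9 is methylated with Me3OBF4 to 14.

**Step 3.**
- What may go wrong:
  - Face selection by the chiral chromium complex may be insufficient for this unbranched aldehyde.
  - The alkenylchromium may react through its butatrienyl form.
  - Nickel may homocouple the triflate.

**Step 5.**
- What may go wrong:
  - The angelate may isomerise to the tiglate during the heated acyl transfer.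
  - The alcohol may attack the aroyl carbonyl of 8.
- Fallback: the Z alkene is built on the finished ester. It sets out from 6 and comes back at 9.
  - DCC/DMAP esterification of 6 with 2-[bis(2,2,2-trifluoroethoxy)phosphoryl]propanoic acid gives (4S)-7-methyl-3-methylideneoct-6-en-1-yn-4-yl 2-[bis(2,2,2-trifluoroethoxy)phosphoryl]propanoate F10.
  - Still–Gennari olefination of F10 (KN(SiMe3)2, 18-crown-6, THF, −78 °C; acetaldehyde) should give 9 with the ester and the new methyl group cis.

## Further compounds

F1 | step 8 | 2,4-dimethoxy-3-methylphenol | Oc1ccc(OC)c(C)c1OC
F2 | step 8 | 1-(methoxymethoxy)-2,4-dimethoxy-3-methylbenzene | COCOc1ccc(OC)c(C)c1OC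
F3 | step 8 | 1-[2-(methoxymethoxy)-3,5-dimethoxy-4-methylphenyl]ethan-1-one | CC(=O)c1cc(OC)c(C)c(OC)c1OCOC
F4 | step 8 | 1-[2-(methoxymethoxy)-3,5-dimethoxy-4-methylphenyl]ethenyl trifluoromethanesulfonate | C=C(OS(=O)(=O)C(F)(F)F)c1cc(OC)c(C)c(OC)c1OCOC
F5 | step 8 | (3S)-2-[2-(methoxymethoxy)-3,5-dimethoxy-4-methylphenyl]-6-methylhepta-1,5-dien-3-ol | C=C(c1cc(OC)c(C)c(OC)c1OCOC)[C@H](CC=C(C)C)O
F6 | step 8 | (3S)-2-[2-(methoxymethoxy)-3,5-dimethoxy-4-methylphenyl]-6-methylhepta-1,5-dien-3-yl (2Z)-2-methylbut-2-enoate | C=C(c1cc(OC)c(C)c(OC)c1OCOC)[C@H](CC=C(C)C)OC(=O)/C(C)=C\C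
F7 | step 7 | (2Z)-3-methoxy-2-methylprop-2-enoic acid | CO/C=C(/C)C(=O)O
F8 | step 7 | (2Z)-3-methoxy-2-methylprop-2-enoyl chloride | CO/C=C(/C)C(=O)Cl
F9 | step 7 | sodium pentacarbonyl[(2Z)-3-methoxy-2-methylprop-2-enoyl]chromate | CO/C=C(/C)C([O-])=[Cr](=C=O)(=C=O)(=C=O)(=C=O)=C=O.[Na+]
F10 | step 5 | (4S)-7-methyl-3-methylideneoct-6-en-1-yn-4-yl 2-[bis(2,2,2-trifluoroethoxy)phosphoryl]propanoate (both epimers at the phosphonate carbon) | C=C(C#C)[C@H](CC=C(C)C)OC(=O)C(C)P(=O)(OCC(F)(F)F)OCC(F)(F)F
A1 | alternative 1 | 4,6-dimethoxy-5-methyl-2-(4,4,5,5-tetramethyl-1,3,2-dioxaborolan-2-yl)phenol | COc1cc(B2OC(C)(C)C(C)(C)O2)c(O)c(OC)c1C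
A2 | alternative 1 | (3S)-2-bromo-6-methylhepta-1,5-dien-3-ol | C=C(Br)[C@H](CC=C(C)C)O
A3 | alternative 1 | (3S)-2-(2-hydroxy-3,5-dimethoxy-4-methylphenyl)-6-methylhepta-1,5-dien-3-ol | C=C(c1cc(OC)c(C)c(OC)c1O)[C@H](CC=C(C)C)O
A4 | alternative 2 | 3-methoxy-4-methylcyclobut-3-ene-1,2-dione | COC1=C(C)C(=O)C1=O
A5 | alternative 2 | 4-[(4S)-4-(tert-butyldimethylsilyloxy)-7-methyl-3-methylideneocta-1,6-dien-2-yl]-4-hydroxy-3-methoxy-2-methylcyclobut-2-en-1-one (both epimers at the ring carbinol) | COC1=C(C)C(=O)C1(O)C(=C)C(=C)[C@H](CC=C(C)C)O[Si](C)(C)C(C)(C)C
A6 | alternative 2 | 2-[(3S)-3-(tert-butyldimethylsilyloxy)-6-methylhepta-1,5-dien-2-yl]-6-methoxy-5-methylbenzene-1,4-diol | C=C(c1cc(O)c(C)c(OC)c1O)[C@H](CC=C(C)C)O[Si](C)(C)C(C)(C)C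
A7 | alternative 3 | 5-[(3S)-3-(tert-butyldimethylsilyloxy)-6-methylhepta-1,5-dien-2-yl]-2-methylcyclohexane-1,3-dione | C=C(C1CC(=O)C(C)C(=O)C1)[C@H](CC=C(C)C)O[Si](C)(C)C(C)(C)C
A8 | alternative 3 | tert-butyl{[(3S)-2-(3,5-dimethoxy-4-methylphenyl)-6-methylhepta-1,5-dien-3-yl]oxy}dimethylsilane | C=C(c1cc(OC)c(C)c(OC)c1)[C@H](CC=C(C)C)O[Si](C)(C)C(C)(C)C
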